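**Retrosynthetic overview** (cembrane numbering: C1 = ring CH bearing the acrylate; C3–C4 = oxirane; C7=C8; C11 = ketone; C12 = carbinol; C13, C14 = ring CH2; C15–C17 = acrylate)
1. Target 22 comes from enol silane 20 by asymmetric Rubottom oxidation (C12–OH). 20 comes from 17 by methylenation at C15 while the C11 ketone is still masked.
2. 17 comes from the acyclic bromo enone 16. The 14-membered ring is closed at C13–C14 by a nickel-catalysed reductive conjugate addition that traps the enolate as a silyl ether.
3. Enabling feature: in the ring segment C11(=O)–C12(OH)(CH3)–C13H2, C13 is the β-carbon of the ketone and the hydroxyl sits on its α-carbon. The ketol is therefore the oxidised enolate of an isopropenyl ketone, and C14 is a plain CH2 next to the C1 stereocentre.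
4. 16 comes from allylic carbonate 13 and silyl dienol ether 15 (C9–C10, Tsuji allylation). 13 comes from imide 6 and epoxy triflate 3 (C1–C2, Evans alkylation). 3 comes from nerol (Sharpless epoxidation).
5. Ring order: oxirane (step 1); temporary butyrolactone C14–O–C16 (step 5, opened in step 6); 14-membered carbocycle (step 11); transient silyloxy-oxirane (step 13).

Key step: step 11

Remark on the structure: in the given configuration C2 and C5 are cis on the oxirane, so the epoxide belongs to the Z (nerol) series, not the geraniol series.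

**Step 1**
Reactants: 1 nerol
Product: 2 (2R,3S)-2,3-epoxynerol
Conditions: Ti(OiPr)4 (cat.), D-(−)-diethyl tartrate (cat.), t-BuOOH, 4 Å MS, CH2Cl2, −20 °C
Reagents that add atoms: tert-butyl hydroperoxide CC(C)(C)OO
Why: Katsuki–Sharpless asymmetric epoxidation: titanium binds the allylic alcohol so that only the C3=C4 olefin reacts, the Z geometry of nerol becomes the cis relation of C2 and C5 on the oxirane, and D-(−)-tartrate delivers oxygen to the face that gives 3R,4S.

**Step 2**
Reactants: 2 (2R,3S)-2,3-epoxynerol
Product: 3 epoxyneryl triflate (used at once)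
Conditions: Tf2O, 2,6-lutidine, CH2Cl2, −78 °C
Reagents that add atoms: triflic anhydride O=S(=O)(OS(=O)(=O)C(F)(F)F)C(F)(F)F
Why: O-sulfonylation of the primary alcohol with a non-nucleophilic base at low temperature gives a leaving group reactive enough for an imide enolate at −78 °C without touching the oxirane stereocentres.

**Step 3**
Reactants: 4 methyl 4-chloro-4-oxobutanoate; 5 (S)-4-benzyl-1,3-oxazolidin-2-one
Product: 6 methyl 4-[(4S)-4-benzyl-2-oxo-1,3-oxazolidin-3-yl]-4-oxobutanoate
Conditions: n-BuLi, THF, −78 °C; then 4
Reagents that add atoms: none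
Why: N-acylation of the lithiated Evans oxazolidinone by the acid chloride, which reacts far faster than the methyl ester.

**Step 4**
Reactants: 6 succinyl imide; 3 epoxyneryl triflate
Product: 7 C1-alkylated imide (C1 S; oxirane 3R,4S)
Conditions: NaHMDS, THF, −78 °C; then 3, −78 → −30 °C
Reagents that add atoms: none
Why: Evans asymmetric alkylation: NaHMDS deprotonates the more acidic imide α-CH2 to the chelated Z-enolate, whose face opposite the benzyl group attacks the primary triflate in an SN2 step much faster than opening of the hindered trisubstituted oxirane, which sets C1 as S.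

**Step 5**
Reactants: 7 C1-alkylated imide
Product: 8 (4S)-4-(epoxynerylmethyl-type) butyrolactone (ring O–C14–C1–C15–C16)
Conditions: LiBH4, H2O (1 equiv), THF, 0 °C
Reagents that add atoms: none
Why: Reductive cleavage of the N-acyl oxazolidinone by LiBH4 (ester and oxirane react more slowly), after which the C14 alkoxide closes onto the C16 methyl ester, so that the temporary butyrolactone keeps this oxygen away from the neighbouring oxirane and C1 is not touched.

**Step 6**
Reactants: 8 butyrolactone
Product: 11 methyl (3S)-3-(bromomethyl)-4-[(2R,3S)-3-methyl-3-(4-methylpent-3-en-1-yl)oxiran-2-yl]butanoate, via potassium hydroxy carboxylate 9 (not isolated), via hydroxy ester 10 (not isolated)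
Conditions: KOH, MeOH–H2O, rt, evaporate; MeI, DMF, 0 °C; extract; CBr4, PPh3, 2,6-lutidine (cat.), CH2Cl2, 0 °C
Reagents that add atoms: potassium hydroxide [K+].[OH-]; iodomethane CI; carbon tetrabromide BrC(Br)(Br)Br
Why: Lactone saponification, SN2 O-methylation of the carboxylate (neutral, so that relactonisation and 5-exo attack of the free C14 hydroxyl on the oxirane are held back) and immediate Appel bromination turn the temporary ring into the methyl ester and the primary C14 bromide without change at any stereocentre.

**Step 7**
Reactants: 11 bromo ester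
Product: 12 (7E)-C9 allylic alcohol
Conditions: SeO2 (cat.), t-BuOOH, CH2Cl2, 0 °C → rt
Reagents that add atoms: tert-butyl hydroperoxide CC(C)(C)OO
Why: Riley-type allylic oxidation (ene reaction, then [2,3]-sigmatropic shift) on the only remaining olefin oxidises the methyl group trans to the chain and so fixes the 7E geometry with C9 functionalised.

**Step 8**
Reactants: 12 allylic alcohol
Product: 13 allylic methyl carbonate
Conditions: ClCO2Me, pyridine, CH2Cl2, 0 °C
Reagents that add atoms: methyl chloroformate COC(=O)Cl
Why: Acylation of the allylic alcohol with the chloroformate gives the ionisable carbonate needed for palladium.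

**Step 9**
Reactants: 14 3-methylbut-3-en-2-one
Product: 15 trimethyl[(3-methylbuta-1,3-dien-2-yl)oxy]silane
Conditions: LDA (commercial solution), THF, −78 °C; Me3SiCl
Reagents that add atoms: chlorotrimethylsilane C[Si](C)(C)Cl
Why: Kinetic deprotonation of the acetyl methyl group, the only enolisable position, followed by O-silylation gives the cross-conjugated 2-silyloxy diene.

**Step 10**
Reactants: 13 allylic carbonate; 15 silyl dienol ether
Product: 16 acyclic bromo enone (C14–Br; C11(=O)–C12(CH3)=C13H2)
Conditions: Pd2(dba)3·CHCl3 (cat.), dppe (cat.), THF, 65 °C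
Reagents that add atoms: none
Why: Tsuji allylation of a silyl enol ether with an allylic carbonate: Pd(0) ionises the carbonate, the liberated methoxide desilylates 15, and the enolate attacks the less hindered primary terminus C9 of the π-allyl complex with retention of the E olefin, under neutral conditions that leave bromide, ester and oxirane alone.

**Step 11**
Reactants: 16 acyclic bromo enone
Product: 17 macrocyclic triethylsilyl enol ether (1S,3R,4S,7E,11Z) bearing CH2CO2Me at C1
Conditions: NiCl2(dme) (15 mol%), 4,4′,4″-tri-tert-butylterpyridine (15 mol%), Mn powder, Et3SiCl, DMF, 25 °C, 16 added over 20 h (final ca. 2 mM)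
Reagents that add atoms: chlorotriethylsilane CC[Si](Cl)(CC)CC
Why: Proposed new method: Mn reduces Ni(II) to Ni(0), which binds the s-cis isopropenyl ketone and is O-silylated by Et3SiCl to an η3-(1-silyloxy-2-methylallyl)nickel species; after one-electron reduction this abstracts bromine from C14, the primary radical is recaptured by nickel, and reductive elimination joins C14 to the unsubstituted allyl terminus C13. The closest known reactions are the intermolecular nickel-catalysed reductive conjugate addition of primary alkyl bromides to enones (chlorosilane, Mn) and the tin-hydride 14-endo radical macrocyclisations of halo enones used for cembranoids; what is new is the intramolecular, macrocyclic use. One ring is closed, the 14-membered carbocycle, in a formal 14-endo-trig mode at the CH2 terminus of the enone. No stereocentre is formed and C1, C3 and C4 are untouched; the C11=C12 geometry (O and C13 cis, C10 and C13 trans in the ring) follows from the s-cis-bound enone. Ring closure must beat oligomerisation and hydrodebromination (slow addition, no hydrogen donor), C13 must be attacked rather than the carbonyl carbon (allylnickel pathway), and the C14 radical must have no escape, which is why C15 is kept as a saturated CH2CO2Me arm, since an acrylate there would invite 1,2-vinyl migration and act as a second acceptor. The ketone is born masked as a regiodefined enol silane, which permits the ester methylenation of step 12 and marks C12 for oxygenation in step 13.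

**Step 12**
Reactants: 17 macrocyclic enol silane
Product: 20 macrocyclic enol silane acrylate (1S,3R,4S,7E,11Z), via dimethylaminomethyl ester 18 (not isolated), via trimethylammonium iodide 19 (not isolated)
Conditions: LDA, THF, −78 °C; CH2=NMe2+ I−, −78 °C; MeI, THF, rt; DBU, CH2Cl2, rt
Reagents that add atoms: Eschenmoser's salt C=[N+](C)C.[I-]
Why: Eschenmoser methylenation (ester-enolate Mannich reaction, quaternisation, elimination): with the ketone masked the C15 protons are the most acidic in 17, the lithium enolate takes up the iminium salt at −78 °C much faster than the hindered enol silane does, and C15 ends as sp2 so that its transient configuration is irrelevant.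

**Step 13**
Reactants: 20 macrocyclic enol silane acrylate
Product: 22 target CNP0154954.4 (1S,3R,4S,7E,12S), via silyloxy epoxide 21 (not isolated)
Conditions: ent-Shi ketone (L-fructose series, 30 mol%), Oxone, K2CO3, Bu4NHSO4 (cat.), MeCN–DMM/aq. borate–EDTA buffer, −10 → 0 °C
Reagents that add atoms: potassium peroxymonosulfate (Oxone) [K+].[O-]S(=O)(=O)OO
Why: Rubottom oxidation under Shi's asymmetric dioxirane conditions: the electron-rich enol silane should be epoxidised faster than the C7=C8 olefin and the electron-poor acrylate, the L-series ketone is chosen from the spiro transition-state model (the D-ketone gives R,R from trans-disposed olefins, and here C10 and C13 are the trans pair) so that oxygen reaches the face of C12 that gives 12S, and the silyloxy oxirane collapses in the aqueous buffer to the ketol.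

**Compound list**
1 | nerol, (2Z)-3,7-dimethylocta-2,6-dien-1-ol | CC(C)=CCC/C(C)=C\CO | starting material
2 | [(2R,3S)-3-methyl-3-(4-methylpent-3-en-1-yl)oxiran-2-yl]methanol | OC[C@@H]1[C@@](CCC=C(C)C)(C)O1 | intermediate
3 | triflate of 2 | FC(F)(F)S(=O)(=O)OC[C@@H]1[C@@](CCC=C(C)C)(C)O1 | intermediate
4 | methyl 4-chloro-4-oxobutanoate | COC(=O)CCC(=O)Cl | starting material
5 | (S)-4-benzyl-1,3-oxazolidin-2-one | O=C1N[C@@H](Cc2ccccc2)CO1 | starting material
6 | methyl 4-[(4S)-4-benzyl-2-oxo-1,3-oxazolidin-3-yl]-4-oxobutanoate | COC(=O)CCC(=O)N1[C@@H](Cc2ccccc2)COC1=O | intermediate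
7 | methyl (3S)-3-{[(4S)-4-benzyl-2-oxooxazolidin-3-yl]carbonyl}-4-[(2R,3S)-3-methyl-3-(4-methylpent-3-enyl)oxiran-2-yl]butanoate | COC(=O)C[C@@H](C(=O)N1[C@@H](Cc2ccccc2)COC1=O)C[C@@H]1[C@@](CCC=C(C)C)(C)O1 | intermediate
8 | (4S)-4-{[(2R,3S)-3-methyl-3-(4-methylpent-3-enyl)oxiran-2-yl]methyl}oxolan-2-one | O=C1C[C@H](C[C@@H]2[C@@](CCC=C(C)C)(C)O2)CO1 | intermediate
9 | potassium (3S)-3-(hydroxymethyl)-4-(oxiranyl)butanoate from 8 | [K+].[O-]C(=O)C[C@@H](CO)C[C@@H]1[C@@](CCC=C(C)C)(C)O1 | intermediate
10 | methyl ester of 9 (C14–OH) | COC(=O)C[C@@H](CO)C[C@@H]1[C@@](CCC=C(C)C)(C)O1 | intermediate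
11 | bromo ester (C14–Br) | COC(=O)C[C@@H](CBr)C[C@@H]1[C@@](CCC=C(C)C)(C)O1 | intermediate
12 | bromo ester with (E)-5-hydroxy-4-methylpent-3-enyl chain (C9–OH) | COC(=O)C[C@@H](CBr)C[C@@H]1[C@@](CC/C=C(/CO)C)(C)O1 | intermediate
13 | methyl carbonate of 12 | COC(=O)C[C@@H](CBr)C[C@@H]1[C@@](CC/C=C(/COC(=O)OC)C)(C)O1 | intermediate
14 | 3-methylbut-3-en-2-one | CC(=O)C(C)=C | starting material
15 | trimethyl[(3-methylbuta-1,3-dien-2-yl)oxy]silane | C=C(O[Si](C)(C)C)C(C)=C | intermediate
16 | acyclic bromo enone (seco compound; C14–Br and isopropenyl ketone) | COC(=O)C[C@@H](CBr)C[C@@H]1[C@@](CC/C=C(/CCC(=O)C(C)=C)C)(C)O1 | intermediate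
17 | 14-membered carbocycle: CH2CO2Me on C1 (S), cis-3R,4S-oxirane, 7E olefin, C11(OSiEt3)=C12(CH3) with O and C13 cis | COC(=O)C[C@H]1CC/C(C)=C(O[Si](CC)(CC)CC)/CC/C(C)=C/CC[C@]2(C)O[C@@H]2C1 | intermediate
18 | 17 with CH2NMe2 on C15 (C15 epimers) | COC(=O)C(CN(C)C)[C@H]1CC/C(C)=C(O[Si](CC)(CC)CC)/CC/C(C)=C/CC[C@]2(C)O[C@@H]2C1 | intermediate
19 | methiodide of 18 | COC(=O)C(C[N+](C)(C)C)[C@H]1CC/C(C)=C(O[Si](CC)(CC)CC)/CC/C(C)=C/CC[C@]2(C)O[C@@H]2C1.[I-] | intermediate
20 | 17 with C15=C17H2 (methyl acrylate on C1) | C=C(C(=O)OC)[C@H]1CC/C(C)=C(O[Si](CC)(CC)CC)/CC/C(C)=C/CC[C@]2(C)O[C@@H]2C1 | intermediate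
21 | C11–C12 silyloxy oxirane of 20 | C=C(C(=O)OC)[C@H]1CC[C@]2(C)O[C@@]2(O[Si](CC)(CC)CC)CC/C(C)=C/CC[C@]3(C)O[C@@H]3C1 | intermediate
22 | CNP0154954.4 | C=C(C(=O)OC)[C@H]1CC[C@](C)(O)C(=O)CC/C(C)=C/CC[C@]2(C)O[C@@H]2C1 | target

**Step count and linear sequence**
- Total steps: 13.
- Longest linear sequence: 11 (steps 1, 2, 4–8 and 10–13, from nerol).

**Steps most likely to fail**

1. **Step 11.**
 - Risks: oligomerisation instead of ring closure; premature reduction of the C–Br bond; opening of the oxirane by chlorosilane and halide.
 - Fallback: sets out from 16. A silane-mediated Giese 14-endo radical macrocyclisation ((Me3Si)3SiH, AIBN, benzene, 80 °C, syringe pump, ca. 2 mM) should give the macrocyclic ketone F1 as C12 epimers. Thermodynamic enol silylation with bromomagnesium diisopropylamide, Et3SiCl and Et3N then selects the more substituted enolate. The route is rejoined at 17.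

2. **Step 13.**
 - Risks: poor discrimination between the two faces of a tetrasubstituted enol ether whose C12 substituents (CH3 and CH2) differ little; competing epoxidation of C7=C8.
 - Fallback: sets out from 20 and abandons oxidation of the neutral enol ether. Fluoride (TBAT, THF, −78 °C) releases the tetrabutylammonium enolate F2. This is hydroxylated in situ by an enantiopure (camphorylsulfonyl)oxaziridine (Davis oxidation); both antipodes are available, so the pair matched to the macrocycle can be used. The route is rejoined at 22.

3. **Step 4.**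
 - Risks: slow SN2 on the β-branched epoxy triflate relative to enolate decomposition; ionisation of the triflate.
 - Fallback: sets out from 1 and 6 and postpones the epoxide.
 - PBr3 converts nerol into neryl bromide F3.
 - The sodium enolate of 6 is alkylated with this allylic halide to imide F4.
 - LiBH4 gives lactone F5.
 - KOH gives potassium salt F6, MeI gives hydroxy ester F7, and CBr4/PPh3 gives bromo ester F8.
 - SeO2/t-BuOOH oxidises the terminal prenyl unit to allylic alcohol F9, and ClCO2Me gives carbonate F10.
 - A Shi epoxidation with the D-fructose-derived ketone then attacks the C3=C4 olefin, because C7=C8 is deactivated by the allylic carbonate. The route is rejoined at 13.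

**Further compounds**
F1 | step 11 | macrocyclic ketone (C12–H epimers; CH2CO2Me on C1) | COC(=O)C[C@H]1CCC(C)C(=O)CC/C(C)=C/CC[C@]2(C)O[C@@H]2C1
F2 | step 13 | tetrabutylammonium C11–C12 enolate of the macrocyclic acrylate | C=C(C(=O)OC)[C@H]1CC/C(C)=C([O-])/CC/C(C)=C/CC[C@]2(C)O[C@@H]2C1.CCCC[N+](CCCC)(CCCC)CCCC
F3 | step 4 | neryl bromide | CC(C)=CCC/C(C)=C\CBr
F4 | step 4 | C1-nerylated imide | COC(=O)C[C@@H](C(=O)N1[C@@H](Cc2ccccc2)COC1=O)C/C=C(/C)CCC=C(C)C
F5 | step 4 | (4S)-4-neryloxolan-2-one | O=C1C[C@H](C/C=C(/C)CCC=C(C)C)CO1
F6 | step 4 | potassium hydroxy carboxylate from F5 | [K+].[O-]C(=O)C[C@@H](CO)C/C=C(/C)CCC=C(C)C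
F7 | step 4 | hydroxy methyl ester | COC(=O)C[C@@H](CO)C/C=C(/C)CCC=C(C)C
F8 | step 4 | bromo methyl ester (3Z-diene) | COC(=O)C[C@@H](CBr)C/C=C(/C)CCC=C(C)C
F9 | step 4 | C9 allylic alcohol (3Z,7E) | COC(=O)C[C@@H](CBr)C/C=C(/C)CC/C=C(/CO)C
F10 | step 4 | C9 methyl carbonate (3Z,7E) | COC(=O)C[C@@H](CBr)C/C=C(/C)CC/C=C(/COC(=O)OC)C
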